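**Assumption:** the target has no stereogenic centre and is achiral, so "single enantiomer" is read as the single geometric isomer drawn, with both stereogenic double bonds E. All four starting materials (1, 2, 4, 5) are taken as catalogue chemicals.

## The problem

The target is a chalcone in which a resorcinol-derived ring A and a 4-hydroxyphenyl ring B are joined by a C(=O)–Cα=Cβ bridge; the skeleton is simple and the difficulty lies in its functional groups. Its three phenolic oxygens are in three different states (O-4' carries the geranyl chain, O-2' is free and hydrogen-bonded to the ketone, O-4 on ring B is free), and a synthesis has to tell them apart, ideally without protecting groups. There are no stereocentres; the stereo-elements are the 2E double bond of the geranyl chain, which must be carried through unchanged, and the E enone double bond, which must be made. The geranyl aryl ether is allylic: acid ionises it and cyclises the 1,5-diene, and strong heating brings on the aromatic Claisen rearrangement. The 2'-hydroxy enone closes by 6-endo oxa-Michael addition under acid or base, so long exposure to either should be avoided once the enone exists. The classical base-mediated condensation therefore needs the ring-B phenol masked and later unmasked with acid, which is what the geranyl ether and the enone tolerate least. The feature that allows a different union is the free hydroxyl on C-2' of ring A, ortho to C-1', the carbon that carries the ketone carbonyl: with hydrogen in place of Cα this is the O–H/CHO pair of a salicylaldehyde. That pair chelates rhodium and allows the formyl C–H bond to be added across an alkyne.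

## Retrosynthesis

Disconnection 1 (8 ⇒ 3 + 7). The C(=O)–Cα bond is cut and the hydrogen on Cβ is returned to the carbonyl carbon. This is the retron of an alkyne hydroacylation and leads to salicylaldehyde 3 and 4-ethynylphenol 7. Against the neighbouring Cα=Cβ cut (aldol), this cut needs no enolate, no stoichiometric base and no protection of O-4; against the Cβ–aryl cut (Heck), it avoids an unsubstituted o-hydroxyaryl vinyl ketone. Both precursors are monoaryl compounds without the enone, all atoms of 3 and 7 appear in 8, and the E geometry is a mechanistic consequence of syn addition. The forward reaction must activate the formyl C–H of 3 without decarbonylation, deliver the acyl group to the terminal alkyne carbon, and leave the free phenol of 7, the allylic ether and the two trisubstituted alkenes untouched.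

Disconnection 2 (3 ⇒ 1 + 2). The O-4–CH2 bond of the geranyl ether is cut, giving 2,4-dihydroxybenzaldehyde 1 and geranyl bromide 2. The cut is placed here, not at the end, because in 1 the two hydroxyls differ sharply: O-2 is chelated to the aldehyde, while O-4 is para to it and acidic, whereas in 8 two non-chelated phenols would compete. The forward reaction is a mild-base O-alkylation that must stop at the mono-ether and proceed by direct SN2 substitution, so that the 2E geometry of 2 is carried over.

Disconnection 3 (7 ⇒ 6 ⇒ 4 + 5). The C(sp)–H of 7 is traced to a C(sp)–Si bond in 6, and the aryl–C(sp) bond of 6 is cut to 4-iodophenol 4 and ethynyltrimethylsilane 5. Alkyne 7 keeps poorly, so it is released from the stable silyl alkyne 6 just before use. The Sonogashira coupling tolerates the free phenol, and the silyl cap prevents double arylation.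

## Roads not taken

Alternative 1: Claisen–Schmidt condensation, the obvious route. The cut is Cα=Cβ. In the forward sense the acetophenone 1-[4-(geranyloxy)-2-hydroxyphenyl]ethan-1-one A1 is condensed under hydroxide with 4-(methoxymethoxy)benzaldehyde A2 to give the MOM-protected chalcone A3, and the acetal of A3 is then removed with acid to give 8. The chosen plan is better because unprotected 4-hydroxybenzaldehyde is a vinylogous carboxylate under the basic conditions and a poor electrophile, so O-4 has to be masked as in A2. The unmasking of A3 then needs acid, which threatens the allylic aryl ether and promotes oxa-Michael closure of the 2'-hydroxy enone. Counting the preparation of A1 and A2, the sequence is four steps with a protect/deprotect pair and stoichiometric base, whereas the hydroacylation joins unprotected halves under near-neutral, redox-neutral conditions.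

Alternative 2: late-stage, biosynthesis-like O-geranylation. The cut is O-4'–CH2 of the geranyl ether, made last, as a prenyltransferase would. In the forward sense isoliquiritigenin A4 is alkylated with 2 and mild base. The chosen plan is better because A4 has two non-chelated phenols of similar acidity: O-4' is para to the ketone and O-4 is para to it through the enone. A reagent, unlike an enzyme pocket, is expected to give the regioisomeric 4-O-geranyl ether A5 and over-alkylation as well. A4 would also have to be made first by the chemistry of Alternative 1. The chosen plan alkylates 1, where the only competitor is the chelated hydroxyl.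

Alternative 3: Mizoroki–Heck arylation. The cut is Cβ–C-1 of ring B. In the forward sense the vinyl ketone 1-[4-(geranyloxy)-2-hydroxyphenyl]prop-2-en-1-one A6 is coupled with 4-iodophenol 4 under Pd(0) and base. The chosen plan is better because A6 is an o-hydroxyaryl vinyl ketone: under the base and heat of a Heck reaction it is expected to polymerise and to close by oxa-Michael addition to 7-(geranyloxy)chroman-4-one A7. A6 also takes several steps to prepare. The hydroacylation builds the same bridge from a stable aldehyde and never passes through an unsubstituted enone.

Key step: step 4

## Route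

Step 1
Reactants: 1 2,4-dihydroxybenzaldehyde; 2 geranyl bromide, (2E)-1-bromo-3,7-dimethylocta-2,6-diene
Product: 3 4-{[(2E)-3,7-dimethylocta-2,6-dien-1-yl]oxy}-2-hydroxybenzaldehyde
Conditions: KHCO3 (1.2 equiv), 2 (1.0 equiv), MeCN, 60 °C
Reagents that add atoms: none
Why: Williamson etherification; bicarbonate ionises only the 4-OH para to the aldehyde, while the 2-OH stays locked in its hydrogen bond to the carbonyl, and SN2 attack at the primary allylic carbon leaves the 2E double bond of the chain unchanged.

Step 2
Reactants: 4 4-iodophenol; 5 ethynyltrimethylsilane
Product: 6 4-[(trimethylsilyl)ethynyl]phenol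
Conditions: PdCl2(PPh3)2 (2 mol%), CuI (4 mol%), Et3N, THF, rt, Ar
Reagents that add atoms: none
Why: Sonogashira coupling of an aryl iodide, which proceeds at room temperature in the presence of a free phenol; the silyl cap rules out a second arylation.

Step 3
Reactants: 6 4-[(trimethylsilyl)ethynyl]phenol
Product: 7 4-ethynylphenol
Conditions: K2CO3 (0.3 equiv), MeOH, rt; pH 7 buffer work-up, short silica plug, used at once
Reagents that add atoms: none
Why: base-catalysed methanolysis of the alkynyl C–Si bond, a standard protodesilylation that leaves the phenol untouched; copper is removed in step 2 so that oxidative alkyne dimerisation is not catalysed here.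

Step 4
Reactants: 3 4-{[(2E)-3,7-dimethylocta-2,6-dien-1-yl]oxy}-2-hydroxybenzaldehyde; 7 4-ethynylphenol
Product: 8 (2E)-1-(4-{[(2E)-3,7-dimethylocta-2,6-dien-1-yl]oxy}-2-hydroxyphenyl)-3-(4-hydroxyphenyl)prop-2-en-1-one
Conditions: [Rh(cod)Cl]2 (2.5 mol%), dppf (5 mol%), Na2CO3 (10 mol%), toluene, 80 °C, Ar; 7 (1.3 equiv) added as a toluene–THF solution over 2 h
Reagents that add atoms: none
Why: Chelation-assisted intermolecular alkyne hydroacylation, whose closest known reaction type is the Rh(I)/diphosphine-catalysed addition of salicylaldehydes to internal and terminal alkynes. Carbonate-assisted exchange should place the aryloxide of 3 on Rh(I), and oxidative addition of the adjacent formyl C–H then gives a five-membered O,C-chelated acyl rhodium(III) hydride whose chelate ring holds the acyl group against decarbonylation. The triple bond of 7 coordinates and inserts into Rh–H in syn fashion with rhodium at the unsubstituted terminus, as the bulk of dppf and the usual sense for aryl-substituted alkynes in this reaction class (acyl remote from the arene) suggest, and acyl–vinyl reductive elimination followed by proton exchange with the next molecule of 3 releases 8. No ring is closed and no stereocentre is formed; the one new stereo-element is the Cα=Cβ double bond, and its E geometry follows from syn delivery of H and acyl across the alkyne and is also the thermodynamically favoured one. The step needs the formyl C–H of 3 to react in preference to the O–H of 7, which is secured because 3 is the more acidic phenol and the only one that can chelate. It needs the terminal alkyne to react in preference to the two trisubstituted geranyl alkenes, which bind rhodium weakly and are not expected to insert, and it needs the linear enone over the branched one. Slow addition of 7 should hold back alkyne oligomerisation, and 80 °C is far below the temperature of the aromatic Claisen rearrangement, so the geranyl ether and its 2E double bond should pass through unchanged.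

## Compound list

1 | 2,4-dihydroxybenzaldehyde | O=Cc1ccc(O)cc1O | starting material
2 | geranyl bromide, (2E)-1-bromo-3,7-dimethylocta-2,6-diene | CC(C)=CCC/C(C)=C/CBr | starting material
3 | 4-{[(2E)-3,7-dimethylocta-2,6-dien-1-yl]oxy}-2-hydroxybenzaldehyde | CC(C)=CCC/C(C)=C/COc1ccc(C=O)c(O)c1 | intermediate
4 | 4-iodophenol | Oc1ccc(I)cc1 | starting material
5 | ethynyltrimethylsilane | C#C[Si](C)(C)C | starting material
6 | 4-[(trimethylsilyl)ethynyl]phenol | C[Si](C)(C)C#Cc1ccc(O)cc1 | intermediate
7 | 4-ethynylphenol | C#Cc1ccc(O)cc1 | intermediate
8 | (2E)-1-(4-{[(2E)-3,7-dimethylocta-2,6-dien-1-yl]oxy}-2-hydroxyphenyl)-3-(4-hydroxyphenyl)prop-2-en-1-one | CC(C)=CCC/C(C)=C/COc1ccc(C(=O)/C=C/c2ccc(O)cc2)c(O)c1 | target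

## Step count and risks

Total steps: 4. Longest linear sequence: 3 steps (4 → 6 → 7 → 8). The other branch is 1 → 3 → 8.

**Step 4 (key step).** Several processes could go wrong:
- hydrometalation in the wrong sense, placing the acyl group on the aryl-bearing alkyne carbon, because a terminal alkyne offers a smaller steric bias than an internal one;
- rhodium-mediated oligomerisation of the terminal arylacetylene, which would use up 7;
- binding of the catalyst by the phenoxide of 7 or by the chelating product;
- slow oxa-Michael closure of the product under carbonate at 80 °C;
- rhodium hydride-induced isomerisation or ionisation of the allylic ether.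

Fallback: a stepwise, stoichiometric version of the same union that sets out from 7 and 3 and returns at 8. Alkyne 7 is silylated (TBSCl, imidazole, DMF) to tert-butyl(4-ethynylphenoxy)dimethylsilane F1. F1 is hydrozirconated with Cp2Zr(H)Cl in CH2Cl2, which is reliably anti-Markovnikov and syn, and transmetalated with Me2Zn. The alkenylzinc is added to 3, whose phenol has first been turned into its zinc phenoxide with one equivalent of Me2Zn. This should give the racemic allylic alcohol 5-(geranyloxy)-2-[(2E)-1-hydroxy-3-{4-[(tert-butyldimethylsilyl)oxy]phenyl}prop-2-en-1-yl]phenol F2. Oxidation of the doubly activated carbinol of F2 with MnO2 in CH2Cl2 should give the silyl-protected chalcone (2E)-1-[4-(geranyloxy)-2-hydroxyphenyl]-3-{4-[(tert-butyldimethylsilyl)oxy]phenyl}prop-2-en-1-one F3. Acetic acid-buffered TBAF in THF at 0 °C then desilylates F3 to 8.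

**Step 3.** The free terminal arylacetylene 7 may polymerise or couple oxidatively during concentration or storage, since it is an electron-rich phenol and a reactive alkyne at once.

Fallback: carry the ring-B phenol masked through the alkyne release and the coupling, setting out from 6 and returning at 8. Compound 6 is silylated (TIPSCl, imidazole) to triisopropyl{4-[(trimethylsilyl)ethynyl]phenoxy}silane F4. K2CO3/MeOH removes only the alkynyl silyl group of F4 and should give the stable (4-ethynylphenoxy)triisopropylsilane F5. Hydroacylation of F5 with 3 under the conditions of step 4 should give the TIPS-protected chalcone (2E)-1-[4-(geranyloxy)-2-hydroxyphenyl]-3-{4-[(triisopropylsilyl)oxy]phenyl}prop-2-en-1-one F6. Buffered TBAF then converts F6 into 8.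

**Step 1.** Further alkylation at the chelated O-2, C-alkylation of the ambident phenoxide, or SN2' attack on the allylic bromide could lower the yield of the mono-ether.

Fallback: install the formyl group after the ether, so that the O-2/CHO relationship never has to be differentiated by alkylation. The sequence sets out from 2 and returns at 3. An excess of resorcinol is mono-alkylated with 2 (K2CO3, acetone) to 3-{[(2E)-3,7-dimethylocta-2,6-dien-1-yl]oxy}phenol F7. Magnesium-mediated ortho-formylation of F7 (MgCl2, Et3N, paraformaldehyde, MeCN, reflux) should then place the aldehyde ortho to the free hydroxyl and para to the ether, at the less hindered position, to give 3.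

## Further compounds

F1 | step 4 | tert-butyl(4-ethynylphenoxy)dimethylsilane | C#Cc1ccc(O[Si](C)(C)C(C)(C)C)cc1
F2 | step 4 | racemic 5-(geranyloxy)-2-[(2E)-1-hydroxy-3-{4-[(tert-butyldimethylsilyl)oxy]phenyl}prop-2-en-1-yl]phenol | CC(C)=CCC/C(C)=C/COc1ccc(C(O)/C=C/c2ccc(O[Si](C)(C)C(C)(C)C)cc2)c(O)c1
F3 | step 4 | (2E)-1-[4-(geranyloxy)-2-hydroxyphenyl]-3-{4-[(tert-butyldimethylsilyl)oxy]phenyl}prop-2-en-1-one | CC(C)=CCC/C(C)=C/COc1ccc(C(=O)/C=C/c2ccc(O[Si](C)(C)C(C)(C)C)cc2)c(O)c1
F4 | step 3 | triisopropyl{4-[(trimethylsilyl)ethynyl]phenoxy}silane | CC(C)[Si](Oc1ccc(C#C[Si](C)(C)C)cc1)(C(C)C)C(C)C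
F5 | step 3 | (4-ethynylphenoxy)triisopropylsilane | C#Cc1ccc(O[Si](C(C)C)(C(C)C)C(C)C)cc1
F6 | step 3 | (2E)-1-[4-(geranyloxy)-2-hydroxyphenyl]-3-{4-[(triisopropylsilyl)oxy]phenyl}prop-2-en-1-one | CC(C)=CCC/C(C)=C/COc1ccc(C(=O)/C=C/c2ccc(O[Si](C(C)C)(C(C)C)C(C)C)cc2)c(O)c1
F7 | step 1 | 3-{[(2E)-3,7-dimethylocta-2,6-dien-1-yl]oxy}phenol | CC(C)=CCC/C(C)=C/COc1cccc(O)c1
A1 | alternative 1 | 1-[4-(geranyloxy)-2-hydroxyphenyl]ethan-1-one | CC(C)=CCC/C(C)=C/COc1ccc(C(C)=O)c(O)c1
A2 | alternative 1 | 4-(methoxymethoxy)benzaldehyde | COCOc1ccc(C=O)cc1
A3 | alternative 1 | (2E)-1-[4-(geranyloxy)-2-hydroxyphenyl]-3-[4-(methoxymethoxy)phenyl]prop-2-en-1-one | CC(C)=CCC/C(C)=C/COc1ccc(C(=O)/C=C/c2ccc(OCOC)cc2)c(O)c1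
A4 | alternative 2 | isoliquiritigenin, (2E)-1-(2,4-dihydroxyphenyl)-3-(4-hydroxyphenyl)prop-2-en-1-one | O=C(/C=C/c1ccc(O)cc1)c1ccc(O)cc1O
A5 | alternative 2 | (2E)-1-(2,4-dihydroxyphenyl)-3-[4-(geranyloxy)phenyl]prop-2-en-1-one | CC(C)=CCC/C(C)=C/COc1ccc(/C=C/C(=O)c2ccc(O)cc2O)cc1
A6 | alternative 3 | 1-[4-(geranyloxy)-2-hydroxyphenyl]prop-2-en-1-one | CC(C)=CCC/C(C)=C/COc1ccc(C(=O)C=C)c(O)c1
A7 | alternative 3 | 7-(geranyloxy)chroman-4-one | CC(C)=CCC/C(C)=C/COc1ccc2c(c1)OCCC2=O
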